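## The problem

Compound 25 is a cyclobutane-1,3-dicarboxylate with aryl groups at C2 and C4 in the α-truxillate arrangement (each aryl cis to one neighbouring carboxyl and trans to the other, the two aryls trans). Both carboxyls are esterified by the same alcohol, (4R,4aS,6R,7S,7aR)-2,4,7-trimethyloctahydro-1H-cyclopenta[c]pyridin-6-ol. Because one aryl is 4-hydroxy-3-methoxyphenyl and the other 4-hydroxyphenyl, the core has no inversion centre and is chiral; the diastereomeric diesters from a racemic core would differ only in which ring carries the methoxy group, so the diacid must be enantiopure before esterification. Each alcohol unit is a cis-fused piperidine–cyclopentane (fusion bond C4a–C7a) with five contiguous stereocentres: H4, H4a and H7a lie on one face together with the C7 methyl and the C6 oxygen, and the C4 methyl lies on the other. C4 cannot be corrected once the ring is saturated and is best taken from the chiral pool; C7a and C7 can be relayed from it and from an alkene geometry, and C4a from the shape of the bicycle, but the C6 oxygen is cis to the C7 methyl, the epimer that hydride addition to a C6 ketone is not expected to give. Reagent choice is limited by the two phenols (acidic enough to compete in a redox esterification), the two basic N-methyl amines, the truxillate centres α to carbonyl groups (epimerisable by strong base) and, early on, an α-methyl aldehyde. The feature that invites the key step is the cyclopentane of the alcohol: C6 bears oxygen between C5 and the methyl-bearing C7, and the ring is fused at C4a–C7a to the N2 piperidine. This is the pattern of a cyclopentenone assembled from an alkyne (C5, C4a), an alkene (C7a, C7) and CO (C6) across the tether C4–C3–N2–C1.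

## Retrosynthesis

**25 from 24.** No skeletal bond is cut; the two phenols are traced back to benzyl ethers in 24. The ethers keep the phenols out of the esterification and fall in a final hydrogenolysis that esters, cyclobutane and amines should tolerate.

**24 from 23 and two molecules of 11.** The two C6–O bonds are cut in the inverting sense, giving the enantiopure diacid 23 and the 6S alcohol 11 (the C6 epimer of the natural alcohol). The neighbouring cut, acylation of a 6R alcohol with retention, would need an alcohol that hydride reduction does not supply and a separate inversion sequence. The cut divides fourteen stereocentres into four (23) and twice five (11), and 11 is needed only once as a synthetic problem. The forward reaction must achieve SN2 displacement twice at a secondary carbon next to a methyl-bearing carbon, and 23 must already be a single enantiomer.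

**11 from 10 and 9.** No skeletal bond is cut. The C6 alcohol and the N-methyl group come from ketone and tert-butyl carbamate in 10 by one hydride reagent, and H4a comes from hydrogenation of the enone 9. The forward steps must deliver hydrogen to C4a and hydride to C6 from the convex face; the second of these leads to 6S, which is why the esterification is planned with inversion.

**9 from 7 (through 8).** Three bonds are cut at once: C4a–C7a, C5–C6 and C6–C7, opening both rings to the acyclic enyne 7 with a single stereocentre. Cuts that close one ring at a time need a preformed ring carrying two or three stereocentres. This cut must relay C4 to C7a (facial selectivity of alkene insertion in the cobalt complex 8) and transfer the (E)-alkene geometry to the C7/C7a pair.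

**7 from 6, 5, 4, 3, 1 and 2.** The alkyne carbon C5 is removed (one-carbon homologation of aldehyde 6) and the aldehyde is traced through alcohol 5 and amine 4 to amide 3. Compound 3 is cut at the N–acyl bond into methyl (R)-3-hydroxy-2-methylpropanoate 1 and (E)-but-2-en-1-amine 2. Bringing nitrogen in by acylation avoids displacement of a β-sulfonyloxy ester by a basic nitrogen nucleophile, which would risk elimination to the methacrylate and loss of configuration. The epimerisable aldehyde 6 then appears only once, directly before use.

**23 from 22, 21, 20, 19, 18, 17, 16, 15, 14, 13 and 12.** The two ring–aryl bonds are cut, not the two ring C–C bonds of a photodimer. A crystal-phase cross-dimerisation of two different cinnamic acids cannot be steered to the head-to-tail hetero-dimer, whereas amide-directed C–H arylation installs each ring separately and fixes its face. Diacid 23 comes from amide ester 21 through the activated imide 22. Compound 21 arises from 18 and iodide 20 (from phenol 19); 18 is the amide epimer of 17, the resolved form of racemic 16; 16 arises from 14 and iodide 15; and 14 is the amide of the commercial cis acid 12 with quinolin-8-amine 13. The forward sequence must stop at mono-arylation, epimerise only the amide-bearing carbon, and cleave the auxiliary without touching the α-centres.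

## Roads not taken

**Alternative 1:** The cut is the C1–C4 bond of the cyclobutane, traced to a pyrrolidine in which a coumarin serves as a cis-locked coumarate. In the forward step PhI(OH)OTs and ammonium carbamate N-aminate the pyrrolidine, and the 1,1-diazene loses N2 to join the two α-carbons with retention, giving the cyclobuta[c]chromenone A1.
- Merits: the two aryl groups come from different building blocks, so the mixed head-to-tail pattern is unambiguous; the lactone differentiates the two carboxyls and fixes one aryl/carboxyl pair cis; and the pyrrolidine could come from a catalytic asymmetric azomethine ylide cycloaddition, so no resolution would be needed.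
- Weak points: the 1,4-biradical is benzylic at both ends and can fragment to two alkenes, a risk that grows with electron-rich aryl groups; the hypervalent iodine reagent can oxidise such rings; the lactone oxygen must later be removed from the arene (opening, triflation, reduction); and the step does nothing for the amino alcohol, which holds ten of the fourteen stereocentres.
- Comparison: for the cyclobutane this road is better than steps 9–15 in absolute stereocontrol, since no material is lost to a resolution. The chosen plan sets against it two C–H arylations on a substrate class where they are established with closely similar alkoxyaryl iodides, and a key step spent on the unit that is used twice.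

**Alternative 2:** The cut is at nitrogen: N2–C1 and N2–C3 are traced to a ring ketone of a cis-bicyclo[3.3.0]octane. In the forward step a chiral hydroxyalkyl azide adds to the ketone and, under BF3·OEt2, one α-carbon migrates to nitrogen with loss of N2, giving lactam A2.
- Merits: the cis ring fusion is present from the first intermediate, the C6 oxygen and C7 methyl are set on a rigid bicycle, and no stoichiometric transition metal is needed.
- Weak points: the two α-carbons of the ketone are both methylene groups, so the migrating group is chosen only by the chiral azide; A2 still lacks the C4 methyl, and lactam enolate alkylation from the convex face would give the wrong C4 epimer unless followed by deprotonation and kinetic protonation; the N-hydroxyalkyl chain must be removed and replaced by methyl; and the bicyclic ketone needs several steps of desymmetrisation first.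
- Comparison: ring fusion is more secure here than in the chosen plan, where it depends on the hydrogenation face. Against that, the chosen plan reaches its cyclisation precursor in five steps, forms three C–C bonds and both rings at once, and carries both methyl groups from the start.

**Alternative 3:** The cut is C4a–C5, traced to a methyl ketone tethered to an α-methyl unsaturated lactam. In the forward step LiN(SiMe3)2 forms the kinetic methyl enolate, which adds 5-exo-trig to the β-carbon, and protonation of the lactam enolate sets C4 to give dione A3.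
- Merits: A3 is saturated and already N-methylated, so a single LiAlH4 reduction of lactam and ketone would lead directly to 11 with no hydrogenation and no cobalt.
- Weak points: the precursor is a ring with two adjacent stereocentres, one of them α to the ketone and epimerisable; enolate formation must choose methyl over the α-methine and over the lactam γ-position; and C4 rests on a protonation whose face is not secured.
- Comparison: after the ring closure this road is shorter than the chosen one. The chosen plan sets against it a precursor with one pool stereocentre, C7 fixed by alkene geometry instead of an epimerisable centre, and two rings closed in one step.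

Key step: step 6

Assumption: amine 2 is used as the free base liberated from its commercial hydrochloride, and the absolute configuration of 17 is assigned after the resolution by X-ray crystallography.

## Route

Step 1
Reactants: 1 methyl (R)-3-hydroxy-2-methylpropanoate; 2 (E)-but-2-en-1-amine
Product: 3 (R)-N-[(E)-but-2-en-1-yl]-3-hydroxy-2-methylpropanamide
Conditions: AlMe3 (2.5 equiv), CH2Cl2, 0 °C to 40 °C
Reagents that add atoms: none
Why: Weinreb-type aminolysis of the ester by the dimethylaluminium amide formed from AlMe3 and 2; the hydroxyl is held as an aluminium alkoxide and the medium is too weakly basic to enolise, so C2 should keep its configuration.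

Step 2
Reactants: 3 (R)-N-[(E)-but-2-en-1-yl]-3-hydroxy-2-methylpropanamide
Product: 4 (S)-3-{[(E)-but-2-en-1-yl]amino}-2-methylpropan-1-ol
Conditions: LiAlH4, THF, reflux; aqueous NaOH work-up
Reagents that add atoms: none
Why: Hydride reduction of a secondary amide to the amine; the isolated (E)-alkene is inert to LiAlH4 and the stereocentre is not touched (the descriptor changes only because the priorities change).

Step 3
Reactants: 4 (S)-3-{[(E)-but-2-en-1-yl]amino}-2-methylpropan-1-ol
Product: 5 tert-butyl [(E)-but-2-en-1-yl][(2S)-3-hydroxy-2-methylpropyl]carbamate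
Conditions: Boc2O, Et3N, CH2Cl2, 0 °C to rt
Reagents that add atoms: di-tert-butyl dicarbonate, CC(C)(C)OC(=O)OC(=O)OC(C)(C)C
Why: Chemoselective N-acylation of the secondary amine in the presence of the primary alcohol; the carbamate later serves as the non-basic tether and as the source of the N-methyl carbon.

Step 4
Reactants: 5 tert-butyl [(E)-but-2-en-1-yl][(2S)-3-hydroxy-2-methylpropyl]carbamate
Product: 6 tert-butyl [(E)-but-2-en-1-yl][(2S)-2-methyl-3-oxopropyl]carbamate
Conditions: Dess–Martin periodinane, CH2Cl2, 0 °C to rt; used crude at once
Reagents that add atoms: none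
Why: Dess–Martin oxidation of a primary alcohol under near-neutral, non-enolising conditions, so the α-methyl stereocentre should survive; alkene and carbamate are inert.

Step 5
Reactants: 6 tert-butyl [(E)-but-2-en-1-yl][(2S)-2-methyl-3-oxopropyl]carbamate
Product: 7 tert-butyl [(E)-but-2-en-1-yl][(2R)-2-methylbut-3-yn-1-yl]carbamate
Conditions: dimethyl (1-diazo-2-oxopropyl)phosphonate, K2CO3, MeOH, 0 °C to rt
Reagents that add atoms: dimethyl (1-diazo-2-oxopropyl)phosphonate, COP(=O)(OC)C(=[N+]=[N-])C(C)=O
Why: Ohira–Bestmann (Seyferth–Gilbert) homologation: methanolysis frees the diazomethylphosphonate anion, which adds to the aldehyde, loses phosphate and N2 and rearranges to the terminal alkyne; α-branched N-protected aldehydes are established substrates at 0 °C.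

Step 6
Reactants: 7 tert-butyl [(E)-but-2-en-1-yl][(2R)-2-methylbut-3-yn-1-yl]carbamate
Product: 9 tert-butyl (4R,7S,7aS)-4,7-dimethyl-6-oxo-1,3,4,6,7,7a-hexahydro-2H-cyclopenta[c]pyridine-2-carboxylate, via alkyne–hexacarbonyldicobalt complex 8 (not isolated)
Conditions: Co2(CO)8 (1.1 equiv), CH2Cl2, rt; then Me3NO·2H2O (excess), 0 °C to rt
Reagents that add atoms: dicobalt octacarbonyl (delivers the C6 carbonyl), [Co].[Co].[C-]#[O+].[C-]#[O+].[C-]#[O+].[C-]#[O+].[C-]#[O+].[C-]#[O+].[C-]#[O+].[C-]#[O+]
Why: Intramolecular Pauson–Khand reaction, the closest known type being the cyclisation of sulfonamide- and carbamate-tethered 1,7-enynes to hexahydrocyclopenta[c]pyridinones. Co2(CO)8 binds the terminal alkyne as complex 8, and the amine N-oxide removes one CO as CO2 to open a site for the alkene. Insertion of the alkene into the cobalt–C4a bond forms C4a–C7a and closes the piperidine in a 6-exo mode through a chair-like tether; CO insertion (C6–C7) and reductive elimination (C5–C6) then close the cyclopentenone as a formal [2+2+1] annulation. C7 relative to C7a is fixed by the alkene, since both new bonds form on one face of the (E)-alkene, so H7 and H7a end trans and the C7 methyl trans to C1. C7a relative to C4 is controlled by the propargylic methyl, which should sit pseudo-equatorial in the chair and so place H4 and H7a cis. The step needs this facial selectivity and needs intramolecular insertion to outrun alkyne oligomerisation; the non-basic carbamate tether and N-oxide promotion at low temperature serve both. Regiochemistry (C6 between the alkyne terminus C5 and the distal alkene carbon C7) is dictated by the tether.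

Step 7
Reactants: 9 tert-butyl (4R,7S,7aS)-4,7-dimethyl-6-oxo-1,3,4,6,7,7a-hexahydro-2H-cyclopenta[c]pyridine-2-carboxylate
Product: 10 tert-butyl (4R,4aS,7S,7aR)-4,7-dimethyl-6-oxooctahydro-2H-cyclopenta[c]pyridine-2-carboxylate
Conditions: H2 (1 atm), Pd/C, EtOAc, rt
Reagents that add atoms: none
Why: Heterogeneous hydrogenation of a trisubstituted enone; hydrogen should reach C4a from the face of H7a, away from C1 and C3 of the piperidine, giving the cis-fused bicycle with H4a cis to H4 and H7a, while ketone and carbamate are untouched.

Step 8
Reactants: 10 tert-butyl (4R,4aS,7S,7aR)-4,7-dimethyl-6-oxooctahydro-2H-cyclopenta[c]pyridine-2-carboxylate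
Product: 11 (4R,4aS,6S,7S,7aR)-2,4,7-trimethyloctahydro-1H-cyclopenta[c]pyridin-6-ol
Conditions: LiAlH4, THF, −78 °C to 0 °C, then reflux
Reagents that add atoms: none
Why: LiAlH4 reduces the cyclopentanone in the cold and the tert-butyl carbamate to N-methyl on heating. Hydride should enter from the convex face, which is also the usual course for a small hydride on a 2-methylcyclopentanone, so the C6 oxygen ends trans to the C7 methyl (6S), the epimer needed for the inverting esterification.

Step 9
Reactants: 12 cis-3-(methoxycarbonyl)cyclobutane-1-carboxylic acid; 13 quinolin-8-amine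
Product: 14 methyl cis-3-(quinolin-8-ylcarbamoyl)cyclobutane-1-carboxylate
Conditions: EDC, DMAP, CH2Cl2, rt
Reagents that add atoms: none
Why: Carbodiimide amide coupling that installs the bidentate 8-aminoquinoline directing group; the neutral conditions leave the cis relationship intact.

Step 10
Reactants: 14 methyl cis-3-(quinolin-8-ylcarbamoyl)cyclobutane-1-carboxylate; 15 1-(benzyloxy)-4-iodobenzene
Product: 16 racemic methyl (1S*,2R*,3R*)-2-[4-(benzyloxy)phenyl]-3-(quinolin-8-ylcarbamoyl)cyclobutane-1-carboxylate (all-cis)
Conditions: Pd(OAc)2 (cat.), Ag2CO3, PivOH, (CF3)2CHOH, 90 °C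
Reagents that add atoms: none
Why: Aminoquinoline-directed C(sp3)–H arylation in a divalent/tetravalent palladium cycle: the N,N-chelated palladium cleaves a methylene C–H cis to the amide and delivers the aryl group to that face, so the ring ends cis to amide and ester. The fluorinated alcohol and pivalic acid are the established means of stopping at mono-arylation, and the product is racemic because the two methylene groups of 14 are enantiotopic.

Step 11
Reactants: 16 racemic methyl (1S*,2R*,3R*)-2-[4-(benzyloxy)phenyl]-3-(quinolin-8-ylcarbamoyl)cyclobutane-1-carboxylate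
Product: 17 methyl (1S,2R,3R)-2-[4-(benzyloxy)phenyl]-3-(quinolin-8-ylcarbamoyl)cyclobutane-1-carboxylate
Conditions: preparative supercritical-fluid chromatography, amylose tris(3,5-dimethylphenylcarbamate) phase, CO2/MeOH
Reagents that add atoms: none
Why: Chromatographic resolution of a racemate on a polysaccharide chiral phase; no bond is made, and resolving the first chiral, neutral intermediate spares all later steps the unwanted antipode.

Step 12
Reactants: 17 methyl (1S,2R,3R)-2-[4-(benzyloxy)phenyl]-3-(quinolin-8-ylcarbamoyl)cyclobutane-1-carboxylate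
Product: 18 methyl (1S,2R,3S)-2-[4-(benzyloxy)phenyl]-3-(quinolin-8-ylcarbamoyl)cyclobutane-1-carboxylate
Conditions: LiOt-Bu, toluene, 50 °C
Reagents that add atoms: none
Why: Base-mediated epimerisation at the amide-bearing carbon: lithium chelation by the amidate and quinoline nitrogen acidifies that C–H, and reprotonation places the amide trans to the aryl ring, relieving all-cis strain. Selective inversion of this carbon over the ester-bearing one under these conditions is established for closely related dialkoxyphenyl amide esters.

Step 13
Reactants: 19 4-iodo-2-methoxyphenol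
Product: 20 1-(benzyloxy)-4-iodo-2-methoxybenzene
Conditions: BnBr, K2CO3, DMF, rt
Reagents that add atoms: benzyl bromide, BrCc1ccccc1
Why: Williamson ether synthesis on a phenoxide; the aryl iodide is inert under these conditions.

Step 14
Reactants: 18 methyl (1S,2R,3S)-2-[4-(benzyloxy)phenyl]-3-(quinolin-8-ylcarbamoyl)cyclobutane-1-carboxylate; 20 1-(benzyloxy)-4-iodo-2-methoxybenzene
Product: 21 methyl (1R,2R,3R,4R)-2-[4-(benzyloxy)-3-methoxyphenyl]-4-[4-(benzyloxy)phenyl]-3-(quinolin-8-ylcarbamoyl)cyclobutane-1-carboxylate
Conditions: Pd(OAc)2 (cat.), Ag2CO3, PivOH, t-BuOH, 75 °C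
Reagents that add atoms: none
Why: Second aminoquinoline-directed C–H arylation at the only remaining methylene; palladium again cleaves the C–H cis to the amide, now on the face opposite the first aryl ring, so the new ring ends cis to the amide and trans to the first ring and the ester, which is the α-truxillate pattern.

Step 15
Reactants: 21 methyl (1R,2R,3R,4R)-2-[4-(benzyloxy)-3-methoxyphenyl]-4-[4-(benzyloxy)phenyl]-3-(quinolin-8-ylcarbamoyl)cyclobutane-1-carboxylate
Product: 23 (1R,3R)-2-[4-(benzyloxy)-3-methoxyphenyl]-4-[4-(benzyloxy)phenyl]cyclobutane-1,3-dicarboxylic acid (α-truxillic configuration), via N-Boc imide 22 (not isolated)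
Conditions: Boc2O, DMAP, MeCN, rt; then LiOH, H2O2, THF/H2O, 0 °C to rt; Na2SO3, then HCl
Reagents that add atoms: hydrogen peroxide, OO; lithium hydroxide, [Li+].[OH-]; di-tert-butyl dicarbonate, CC(C)(C)OC(=O)OC(=O)OC(C)(C)C (its Boc group stays only in 22)
Why: N-Boc activation twists the amide into an imide (22) that hydroperoxide cleaves at the acyl carbonyl, while hydroxide saponifies the methyl ester; these mild conditions should not epimerise the α-centres, and the benzyl ethers are inert.

Step 16
Reactants: 23 (1R,3R)-2-[4-(benzyloxy)-3-methoxyphenyl]-4-[4-(benzyloxy)phenyl]cyclobutane-1,3-dicarboxylic acid; 11 (4R,4aS,6S,7S,7aR)-2,4,7-trimethyloctahydro-1H-cyclopenta[c]pyridin-6-ol (2.2 equiv)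
Product: 24 bis[(4R,4aS,6R,7S,7aR)-2,4,7-trimethyloctahydro-1H-cyclopenta[c]pyridin-6-yl] (1R,3R)-2-[4-(benzyloxy)-3-methoxyphenyl]-4-[4-(benzyloxy)phenyl]cyclobutane-1,3-dicarboxylate
Conditions: PPh3, DIAD, THF, 0 °C to rt
Reagents that add atoms: none
Why: Double Mitsunobu esterification: each carboxylate displaces the alkoxyphosphonium of 11 by SN2 with inversion (6S to 6R), placing the ester oxygen cis to the C7 methyl. The 1,3-trans carboxyls cannot form a cyclic anhydride, the benzyl ethers keep the phenols out of the reaction, and the same inverting coupling of this alcohol is established for the symmetrical diferuloyl analogue.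

Step 17
Reactants: 24 the dibenzyl ether diester
Product: 25 bis[(4R,4aS,6R,7S,7aR)-2,4,7-trimethyloctahydro-1H-cyclopenta[c]pyridin-6-yl] (1R,3R)-2-(4-hydroxy-3-methoxyphenyl)-4-(4-hydroxyphenyl)cyclobutane-1,3-dicarboxylate (CNP0331906.2)
Conditions: H2 (1 atm), Pd/C, MeOH/EtOAc, AcOH (cat.), rt
Reagents that add atoms: none
Why: Hydrogenolysis of two aryl benzyl ethers; esters, cyclobutane and tertiary amines are inert, and a little acetic acid keeps the amines from slowing the catalyst.

## Compound list

1 | methyl (R)-3-hydroxy-2-methylpropanoate | COC(=O)[C@H](C)CO | starting material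
2 | (E)-but-2-en-1-amine | C/C=C/CN | starting material
3 | (R)-N-[(E)-but-2-en-1-yl]-3-hydroxy-2-methylpropanamide | C/C=C/CNC(=O)[C@H](C)CO | intermediate
4 | (S)-3-{[(E)-but-2-en-1-yl]amino}-2-methylpropan-1-ol | C/C=C/CNC[C@H](C)CO | intermediate
5 | tert-butyl [(E)-but-2-en-1-yl][(2S)-3-hydroxy-2-methylpropyl]carbamate | C/C=C/CN(C[C@H](C)CO)C(=O)OC(C)(C)C | intermediate
6 | tert-butyl [(E)-but-2-en-1-yl][(2S)-2-methyl-3-oxopropyl]carbamate | C/C=C/CN(C[C@H](C)C=O)C(=O)OC(C)(C)C | intermediate
7 | tert-butyl [(E)-but-2-en-1-yl][(2R)-2-methylbut-3-yn-1-yl]carbamate | C#C[C@@H](C)CN(C/C=C/C)C(=O)OC(C)(C)C | intermediate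
8 | hexacarbonyldicobalt complex of the alkyne of 7 (not isolated) | [CH]12[Co]3(=C=O)(=C=O)(=C=O)[Co]1(=C=O)(=C=O)(=C=O)C23[C@@H](C)CN(C/C=C/C)C(=O)OC(C)(C)C | intermediate
9 | tert-butyl (4R,7S,7aS)-4,7-dimethyl-6-oxo-1,3,4,6,7,7a-hexahydro-2H-cyclopenta[c]pyridine-2-carboxylate | O=C1C=C2[C@@H](CN(C(=O)OC(C)(C)C)C[C@@H]2C)[C@@H]1C | intermediate
10 | tert-butyl (4R,4aS,7S,7aR)-4,7-dimethyl-6-oxooctahydro-2H-cyclopenta[c]pyridine-2-carboxylate | O=C1C[C@@H]2[C@@H](CN(C(=O)OC(C)(C)C)C[C@@H]2C)[C@@H]1C | intermediate
11 | (4R,4aS,6S,7S,7aR)-2,4,7-trimethyloctahydro-1H-cyclopenta[c]pyridin-6-ol | O[C@H]1C[C@@H]2[C@@H](CN(C)C[C@@H]2C)[C@@H]1C | intermediate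
12 | cis-3-(methoxycarbonyl)cyclobutane-1-carboxylic acid | C1[C@H](C(=O)OC)C[C@@H]1C(=O)O | starting material
13 | quinolin-8-amine | Nc1cccc2cccnc12 | starting material
14 | methyl cis-3-(quinolin-8-ylcarbamoyl)cyclobutane-1-carboxylate | C1[C@H](C(=O)OC)C[C@@H]1C(=O)Nc1cccc2cccnc12 | intermediate
15 | 1-(benzyloxy)-4-iodobenzene | Ic1ccc(OCc2ccccc2)cc1 | starting material
16 | racemic methyl (1S*,2R*,3R*)-2-[4-(benzyloxy)phenyl]-3-(quinolin-8-ylcarbamoyl)cyclobutane-1-carboxylate, all-cis (one enantiomer drawn) | C1[C@H](C(=O)OC)[C@H](c2ccc(OCc3ccccc3)cc2)[C@@H]1C(=O)Nc1cccc2cccnc12 | intermediate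
17 | methyl (1S,2R,3R)-2-[4-(benzyloxy)phenyl]-3-(quinolin-8-ylcarbamoyl)cyclobutane-1-carboxylate | C1[C@H](C(=O)OC)[C@H](c2ccc(OCc3ccccc3)cc2)[C@@H]1C(=O)Nc1cccc2cccnc12 | intermediate
18 | methyl (1S,2R,3S)-2-[4-(benzyloxy)phenyl]-3-(quinolin-8-ylcarbamoyl)cyclobutane-1-carboxylate (amide trans to aryl, ester cis to aryl) | C1[C@H](C(=O)OC)[C@H](c2ccc(OCc3ccccc3)cc2)[C@H]1C(=O)Nc1cccc2cccnc12 | intermediate
19 | 4-iodo-2-methoxyphenol | COc1cc(I)ccc1O | starting material
20 | 1-(benzyloxy)-4-iodo-2-methoxybenzene | COc1cc(I)ccc1OCc1ccccc1 | intermediate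
21 | methyl (1R,2R,3R,4R)-2-[4-(benzyloxy)-3-methoxyphenyl]-4-[4-(benzyloxy)phenyl]-3-(quinolin-8-ylcarbamoyl)cyclobutane-1-carboxylate | COc1cc([C@H]2[C@H](C(=O)OC)[C@H](c3ccc(OCc4ccccc4)cc3)[C@H]2C(=O)Nc2cccc3cccnc23)ccc1OCc1ccccc1 | intermediate
22 | N-Boc imide of 21, tert-butyl N-acyl-N-(quinolin-8-yl)carbamate (not isolated) | COc1cc([C@H]2[C@H](C(=O)OC)[C@H](c3ccc(OCc4ccccc4)cc3)[C@H]2C(=O)N(C(=O)OC(C)(C)C)c2cccc3cccnc23)ccc1OCc1ccccc1 | intermediate
23 | (1R,3R)-2-[4-(benzyloxy)-3-methoxyphenyl]-4-[4-(benzyloxy)phenyl]cyclobutane-1,3-dicarboxylic acid, α-truxillic configuration (C1 carboxyl cis to the C2 ring, C3 carboxyl cis to the C4 ring, rings trans) | COc1cc([C@H]2[C@H](C(=O)O)[C@H](c3ccc(OCc4ccccc4)cc3)[C@H]2C(=O)O)ccc1OCc1ccccc1 | intermediate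
24 | bis[(4R,4aS,6R,7S,7aR)-2,4,7-trimethyloctahydro-1H-cyclopenta[c]pyridin-6-yl] ester of 23 | COc1cc([C@H]2[C@H](C(=O)O[C@@H]3C[C@@H]4[C@@H](CN(C)C[C@@H]4C)[C@@H]3C)[C@H](c3ccc(OCc4ccccc4)cc3)[C@H]2C(=O)O[C@@H]2C[C@@H]3[C@@H](CN(C)C[C@@H]3C)[C@@H]2C)ccc1OCc1ccccc1 | intermediate
25 | bis[(4R,4aS,6R,7S,7aR)-2,4,7-trimethyloctahydro-1H-cyclopenta[c]pyridin-6-yl] (1R,3R)-2-(4-hydroxy-3-methoxyphenyl)-4-(4-hydroxyphenyl)cyclobutane-1,3-dicarboxylate | COc1cc([C@H]2[C@H](C(=O)O[C@@H]3C[C@@H]4[C@@H](CN(C)C[C@@H]4C)[C@@H]3C)[C@H](c3ccc(O)cc3)[C@H]2C(=O)O[C@@H]2C[C@@H]3[C@@H](CN(C)C[C@@H]3C)[C@@H]2C)ccc1O | target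

## Step count and least certain steps

Total: 17 steps. Longest linear sequence: 10 steps (steps 1–8, 16, 17); the diacid branch is 8 steps to the target (steps 9–12, 14–17).

**Step 6 (key step).** A 1,7-enyne with a 1,2-disubstituted alkene inserts slowly, so decomplexation, alkyne oligomerisation or reduction of the complex may overtake cyclisation. Facial control by the single C4 methyl may also be incomplete, because its pseudo-equatorial preference is opposed by allylic strain towards the cobalt-bound C5. The fallback separates ring closure from introduction of the C7 methyl and sets out from 1. Aminolysis with allylamine under the conditions of step 1 gives (R)-N-allyl-3-hydroxy-2-methylpropanamide F1; LiAlH4 gives (S)-3-(allylamino)-2-methylpropan-1-ol F2; Boc2O gives the carbamate alcohol F3; Dess–Martin oxidation gives the aldehyde F4; and Ohira–Bestmann homologation gives the N-allyl enyne F5. Its terminal alkene is the best-behaved class for cobalt-mediated cyclisation, and Co2(CO)8 then Me3NO (through the hexacarbonyldicobalt complex F6, not isolated) should give the C7-unsubstituted enone F7. Kinetic deprotonation at C7 with LiN(i-Pr)2 at −78 °C and alkylation with MeI, anti to C1, returns to the route at 9. A remaining C4/C7a mixture would be removed by chromatography at 9, where the isomers are diastereomers.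

**Step 5.** Carbonate in methanol may epimerise the α-methyl aldehyde or trigger β-elimination of the carbamate before homologation is complete. The fallback is the Corey–Fuchs sequence from 6: CBr4 and PPh3 give the dibromoalkene tert-butyl [(E)-but-2-en-1-yl][(2R)-4,4-dibromo-2-methylbut-3-en-1-yl]carbamate F8 without base, and n-BuLi (2 equiv, THF, −78 °C) followed by water returns to the route at 7.

**Step 14.** The second arylation has to cleave a methylene C–H flanked by two substituted carbons, with an electron-rich meta-substituted iodide; low conversion, proto-deiodination and carbonate-induced epimerisation α to the ester are the likely failures. The fallback reverses the order of the two rings so that the methoxy-bearing iodide meets the unhindered methylene, and sets out from 14. Arylation with 20 under the conditions of step 10 gives the racemic all-cis guaiacyl amide ester F9; resolution gives the (1R,2S,3S) enantiomer F10; LiOt-Bu gives the amide epimer F11; and arylation with 15 gives the diaryl amide ester F12, a diastereomer of 21 with amide and ester exchanged. Boc activation (imide F13, not isolated) and LiOH/H2O2 return to the route at 23, because both carbonyl groups become carboxyl.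

**Step 16.** Two SN2 displacements at a secondary carbon next to a methyl-bearing carbon may give way to elimination of the alkoxyphosphonium to a cyclopentene or stop at the mono-ester. The fallback separates inversion from coupling and sets out from 11 and 23. Mitsunobu reaction of 11 with 4-nitrobenzoic acid, a more acidic partner suited to hindered alcohols, gives the inverted 4-nitrobenzoate F14, and K2CO3 in MeOH gives the 6R alcohol F15. Diacid 23 with (COCl)2 and catalytic DMF gives the bis(acyl chloride) F16, and acylation of F15 with F16 (pyridine, DMAP, CH2Cl2, 0 °C) returns to the route at 24 with retention. The same acylation of F15 would serve if step 8 delivered the 6R epimer directly.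

## Further compounds

F1 | step 6 | (R)-N-allyl-3-hydroxy-2-methylpropanamide | C=CCNC(=O)[C@H](C)CO
F2 | step 6 | (S)-3-(allylamino)-2-methylpropan-1-ol | C=CCNC[C@H](C)CO
F3 | step 6 | tert-butyl allyl[(2S)-3-hydroxy-2-methylpropyl]carbamate | C=CCN(C[C@H](C)CO)C(=O)OC(C)(C)C
F4 | step 6 | tert-butyl allyl[(2S)-2-methyl-3-oxopropyl]carbamate | C=CCN(C[C@H](C)C=O)C(=O)OC(C)(C)C
F5 | step 6 | tert-butyl allyl[(2R)-2-methylbut-3-yn-1-yl]carbamate | C#C[C@@H](C)CN(CC=C)C(=O)OC(C)(C)C
F6 | step 6 | hexacarbonyldicobalt complex of the alkyne of F5 (not isolated) | [CH]12[Co]3(=C=O)(=C=O)(=C=O)[Co]1(=C=O)(=C=O)(=C=O)C23[C@@H](C)CN(CC=C)C(=O)OC(C)(C)C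
F7 | step 6 | tert-butyl (4R,7aS)-4-methyl-6-oxo-1,3,4,6,7,7a-hexahydro-2H-cyclopenta[c]pyridine-2-carboxylate | O=C1C=C2[C@@H](CN(C(=O)OC(C)(C)C)C[C@@H]2C)C1
F8 | step 5 | tert-butyl [(E)-but-2-en-1-yl][(2R)-4,4-dibromo-2-methylbut-3-en-1-yl]carbamate | BrC(Br)=C[C@@H](C)CN(C/C=C/C)C(=O)OC(C)(C)C
F9 | step 14 | racemic methyl (1R*,2S*,3S*)-2-[4-(benzyloxy)-3-methoxyphenyl]-3-(quinolin-8-ylcarbamoyl)cyclobutane-1-carboxylate, all-cis (one enantiomer drawn) | COc1cc([C@H]2[C@@H](C(=O)Nc3cccc4cccnc34)C[C@H]2C(=O)OC)ccc1OCc1ccccc1
F10 | step 14 | methyl (1R,2S,3S)-2-[4-(benzyloxy)-3-methoxyphenyl]-3-(quinolin-8-ylcarbamoyl)cyclobutane-1-carboxylate | COc1cc([C@H]2[C@@H](C(=O)Nc3cccc4cccnc34)C[C@H]2C(=O)OC)ccc1OCc1ccccc1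
F11 | step 14 | methyl (1R,2S,3R)-2-[4-(benzyloxy)-3-methoxyphenyl]-3-(quinolin-8-ylcarbamoyl)cyclobutane-1-carboxylate | COc1cc([C@H]2[C@H](C(=O)Nc3cccc4cccnc34)C[C@H]2C(=O)OC)ccc1OCc1ccccc1
F12 | step 14 | methyl (1R,2S,3R,4S)-2-[4-(benzyloxy)-3-methoxyphenyl]-4-[4-(benzyloxy)phenyl]-3-(quinolin-8-ylcarbamoyl)cyclobutane-1-carboxylate | COc1cc([C@H]2[C@H](C(=O)Nc3cccc4cccnc34)[C@H](c3ccc(OCc4ccccc4)cc3)[C@H]2C(=O)OC)ccc1OCc1ccccc1
F13 | step 14 | N-Boc imide of F12 (not isolated) | COc1cc([C@H]2[C@H](C(=O)N(C(=O)OC(C)(C)C)c3cccc4cccnc34)[C@H](c3ccc(OCc4ccccc4)cc3)[C@H]2C(=O)OC)ccc1OCc1ccccc1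
F14 | step 16 | (4R,4aS,6R,7S,7aR)-2,4,7-trimethyloctahydro-1H-cyclopenta[c]pyridin-6-yl 4-nitrobenzoate | O=C(O[C@@H]1C[C@@H]2[C@@H](CN(C)C[C@@H]2C)[C@@H]1C)c1ccc([N+](=O)[O-])cc1
F15 | step 16 | (4R,4aS,6R,7S,7aR)-2,4,7-trimethyloctahydro-1H-cyclopenta[c]pyridin-6-ol | O[C@@H]1C[C@@H]2[C@@H](CN(C)C[C@@H]2C)[C@@H]1C
F16 | step 16 | (1R,3R)-2-[4-(benzyloxy)-3-methoxyphenyl]-4-[4-(benzyloxy)phenyl]cyclobutane-1,3-dicarbonyl dichloride | COc1cc([C@H]2[C@H](C(Cl)=O)[C@H](c3ccc(OCc4ccccc4)cc3)[C@H]2C(Cl)=O)ccc1OCc1ccccc1
A1 | alternative 1 | methyl 6-(benzyloxy)-2-[4-(benzyloxy)-3-methoxyphenyl]-3-oxo-1,2,2a,8b-tetrahydro-3H-cyclobuta[c]chromene-1-carboxylate | COc1cc([C@H]2[C@@H]3C(=O)Oc4cc(OCc5ccccc5)ccc4[C@@H]3[C@H]2C(=O)OC)ccc1OCc1ccccc1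
A2 | alternative 2 | 6-[(tert-butyldimethylsilyl)oxy]-2-(3-hydroxy-3-phenylpropyl)-7-methyloctahydro-3H-cyclopenta[c]pyridin-3-one | O=C1C[C@@H]2C[C@H](O[Si](C)(C)C(C)(C)C)[C@@H](C)[C@@H]2CN1CC[C@H](O)c1ccccc1
A3 | alternative 3 | 2,4,7-trimethylhexahydro-1H-cyclopenta[c]pyridine-3,6(2H,4H)-dione | O=C1C[C@@H]2[C@@H](CN(C)C(=O)[C@@H]2C)[C@@H]1C
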